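The synthesis rests on closing ring A last, at the C2–C3 bond. In one operation three commercial components are assembled around the C5–C10 edge of an (R)-carvone-derived enone: lithiated isobutyronitrile adds to C5 (C4–C5 bond), the C10 enolate so formed adds to phenyl vinyl sulfone (C10–C1 bond), and the α-sulfonyl carbanion at C2 closes onto the nitrile carbon C3. The step exploits that C3 of ring A sits next to the non-enolisable quaternary C4, that C10 is α to the C9 carbonyl, and that C2 is an unfunctionalised methylene. Its precursor is 6-methylcarvone; the C7 isopropenyl group steers C5 and C10 and is later excised to the C7=C8 enone that allows oxygenation of C6.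

Key step: step 2

Remark: atoms carry labdane numbers (decalin C1–C10, side chain C11–C16); α is the face opposite the C10 methyl, β the same face; 5α means 5α-H.
Remark: C8 is epimerisable up to step 6; its configuration does not matter before then, and isolated compounds 8 and 9 are drawn as the more stable 8α-methyl epimer.
Remark: 3-bromofuran-2(5H)-one (22) is taken to be commercially available.

Step 1
Reactants: 1 (R)-(−)-carvone
Product: 2 (5R,6S)-2,6-dimethyl-5-(prop-1-en-2-yl)cyclohex-2-en-1-one (trans-6-methylcarvone)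
Conditions: LiN(i-Pr)2, THF, −78 °C; MeI, −78 → 0 °C
Reagents that add atoms: iodomethane (CI)
Why: Kinetic deprotonation of the enone at the α′ position and C-methylation of the cross-conjugated lithium enolate anti to the isopropenyl group (enolate alkylation) should give 2; the new centre is the future C8, which is erased in step 4 and reset in step 6.

Step 2
Reactants: 2 trans-6-methylcarvone; 3 isobutyronitrile; 4 phenyl vinyl sulfone
Product: 8 7α-isopropenyl-4,4,8α,10β-tetramethyl-2-(phenylsulfonyl)-5α-decalin-3,9-dione, via lithium enolate 5 (not isolated), via lithiated sulfone 6 (not isolated), via enaminosulfone 7 (not isolated)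
Conditions: 3, LiN(i-Pr)2 (1.05 equiv), THF–HMPA, −78 °C; add 2, −78 → −40 °C; add 4, −40 → 0 °C; LiN(i-Pr)2 (1.1 equiv), 0 → 20 °C; then 1 M HCl, THF, 20 °C
Reagents that add atoms: water (O)
Why: Kinetic 1,4-addition of 2-lithio-2-methylpropanenitrile to the β-carbon of 2 (C4–C5) gives the regiodefined C9–C10 enolate 5, which adds to the vinyl sulfone (C10–C1); the α-sulfonyl carbanion 6 then attacks the nitrile carbon (C2–C3) and the N-lithiated enaminosulfone 7 is hydrolysed on acidic work-up, water supplying the C3 oxygen. The closest known reaction type is the sequential Michael–Michael–ring-closure annulation, here terminated by a Thorpe–Ziegler addition of a sulfonyl carbanion to a nitrile. Ring A closes by 6-exo-dig attack of C2 on the sp carbon C3 once the ring B chair places the C1 and C4 branches trans-diequatorial. C5 is set by axial attack anti to the C7 isopropenyl group of the carvone core, and C10 by approach of the sulfone anti to the new pseudoaxial C(CH3)2CN group, which makes the decalin trans-fused with a β-methyl at C10. The step needs 1,4- over 1,2-addition (tertiary nitrile anion in HMPA) and C–C bond formation at the tetrasubstituted C10 without a second intramolecular Michael addition, which is secured because the only enone is consumed in the first event and the nitrile on quaternary C4 cannot enolise. The second portion of amide base keeps the sulfone metallated if the carbanion is quenched by internal proton transfer from C8, and the resulting planar C8 enolate removes the syn-diaxial C8/C10 methyl interaction in the cyclising chair.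

Step 3
Reactants: 8 β-keto sulfone
Product: 9 7α-isopropenyl-4,4,8α,10β-tetramethyl-5α-decalin-3,9-dione
Conditions: SmI2, THF–MeOH, −78 °C
Reagents that add atoms: none
Why: SmI2 cleaves the C2–S bond of the β-keto sulfone by electron transfer (reductive desulfonylation via the samarium enolate) at a temperature at which isolated ketones and the isopropenyl group are inert.

Step 4
Reactants: 9 isopropenyl diketone
Product: 12 4,4,8,10β-tetramethyl-5α-decal-7-ene-3,9-dione, via methoxy hydroperoxide 10 (not isolated), via 7α-acetate 11 (not isolated)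
Conditions: O3, CH2Cl2–MeOH, −78 °C; then Ac2O, Et3N, DMAP, CH2Cl2, 0 → 20 °C; then DBU, 20 °C
Reagents that add atoms: none
Why: Ozonolysis in methanol traps the carbonyl oxide as methoxy hydroperoxide 10, its O-acetylation triggers the Criegee rearrangement in which C7 migrates to oxygen with retention to give acetate 11, and E1cB loss of acetic acid from this β-acetoxy ketone should furnish the C7=C8 enone, so that the stereocontrolling isopropenyl group is excised and C8 becomes trigonal.

Step 5
Reactants: 12 enone
Product: 13 4,4,8,10β-tetramethyl-5α-decal-7-ene-3,6,9-trione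
Conditions: Pd(OH)2/C (cat.), t-BuOOH, K2CO3 (cat.), CH2Cl2, 4 → 20 °C
Reagents that add atoms: tert-butyl hydroperoxide (CC(C)(C)OO)
Why: Palladium-catalysed allylic C–H oxidation of an α,β-enone at its γ-methylene with tert-butyl hydroperoxide (enone to ene-1,4-dione oxidation) should convert C6, the only allylic CH2 of 12, into a ketone, and C5, now epimerisable, is expected to keep the trans ring fusion favoured at equilibrium.

Step 6
Reactants: 13 ene-dione
Product: 14 4,4,8α,10β-tetramethyl-5α-decalin-3,6,9-trione
Conditions: Zn, AcOH, 20 °C; then DBU (cat.), CH2Cl2, 20 °C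
Reagents that add atoms: none
Why: Zinc in acetic acid reduces the electron-poor C7=C8 bond of the ene-1,4-dione chemoselectively (dissolving-metal conjugate reduction), and base equilibration α to the C9 carbonyl should place the C8 methyl equatorial (8α), the 8β epimer being 1,3-diaxial to the C10 methyl.

Step 7
Reactants: 14 trione
Product: 15 3β,6β-dihydroxy-4,4,8α,10β-tetramethyl-5α-decalin-9-one
Conditions: NaBH4 (limiting), MeOH–CH2Cl2, −20 → 0 °C
Reagents that add atoms: none
Why: Hydride reduction with NaBH4 should take the C3 ketone by axial attack (equatorial 3β-OH) and the C6 ketone from the α face because the β face is shielded by the syn-axial C10 and 4β methyl groups (axial 6β-OH), whereas the C9 carbonyl, flanked by quaternary C10 and tertiary C8, is expected to react much more slowly.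

Step 8
Reactants: 15 diol ketone
Product: 16 3β-(tert-butyldimethylsilyloxy)-6β-hydroxy-4,4,8α,10β-tetramethyl-5α-decalin-9-one
Conditions: TBSCl, imidazole, DMF, 20 °C
Reagents that add atoms: tert-butyldimethylsilyl chloride (CC(C)(C)[Si](C)(C)Cl)
Why: Silyl ether formation discriminates the equatorial 3β-OH from the 6β-OH, which is axial and 1,3-diaxial to two methyl groups.

Step 9
Reactants: 16 silyl ether ketone
Product: 17 3β-(tert-butyldimethylsilyloxy)-4,4,8α,10β-tetramethyl-9-methylene-5α-decalin-6β-ol
Conditions: Zn, CH2Br2, TiCl4, THF–CH2Cl2, 0 → 20 °C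
Reagents that add atoms: dibromomethane (BrCBr)
Why: The non-basic gem-dimetallic titanium–zinc methylene reagent (Takai–Lombardo methylenation) olefinates hindered, enolisable ketones where the Wittig reaction is sluggish, so C9=O should become the exocyclic C9=C11 alkene without epimerisation of C8.

Step 10
Reactants: 17 exocyclic alkene
Product: 18 9α,11-epoxy-3β-(tert-butyldimethylsilyloxy)-4,4,8α,10β-tetramethyl-5α-decalin-6β-ol (spiro-oxirane)
Conditions: mCPBA, NaHCO3, CH2Cl2, 0 °C
Reagents that add atoms: 3-chloroperbenzoic acid (OOC(=O)c1cccc(Cl)c1)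
Why: Peracid epoxidation (Prilezhaev reaction) of the electron-rich 1,1-disubstituted alkene should occur from the α face, anti to the adjacent axial C10 methyl group, which places the oxygen 9α and C11 9β and thereby sets the C9 configuration.

Step 11
Reactants: 18 spiro-epoxide
Product: 20 3β-(tert-butyldimethylsilyloxy)-4,4,8α,10β-tetramethyl-9β-vinyl-5α-decalin-6β,9α-diol, via sulfonium alkoxide 19 (not isolated)
Conditions: Me3S+ I−, n-BuLi, THF, −10 → 20 °C
Reagents that add atoms: trimethylsulfonium iodide (C[S+](C)C.[I-])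
Why: Dimethylsulfonium methylide opens the epoxide by SN2 attack at the unsubstituted C11, which leaves the C9–O bond and its configuration untouched, and a second equivalent of ylide brings about β-elimination of dimethyl sulfide from 19 (one-carbon homologation of an epoxide to an allylic alcohol).

Step 12
Reactants: 20 vinyl diol
Product: 21 6β-acetoxy-3β-(tert-butyldimethylsilyloxy)-4,4,8α,10β-tetramethyl-9β-vinyl-5α-decalin-9α-ol
Conditions: Ac2O, DMAP, Et3N, CH2Cl2, 40 °C
Reagents that add atoms: acetic anhydride (CC(=O)OC(C)=O)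
Why: DMAP-catalysed acylation should esterify the secondary 6β-OH, whereas the tertiary 9α-OH flanked by the C8 and C10 substituents does not acylate under these conditions.

Step 13
Reactants: 21 vinyl carbinol acetate; 22 3-bromofuran-2(5H)-one
Product: 24 6β-acetoxy-3β-(tert-butyldimethylsilyloxy)-9α-hydroxylabd-13-en-16,15-olide, via B-alkyl-9-BBN 23 (not isolated)
Conditions: 9-BBN, THF, 20 → 50 °C; then 22, PdCl2(dppf), AsPh3, Cs2CO3, DMF–H2O, 20 °C
Reagents that add atoms: none
Why: Anti-Markovnikov hydroboration of the monosubstituted alkene with 9-BBN and B-alkyl Suzuki–Miyaura coupling of borane 23 with the α-bromobutenolide should forge the C12–C13 bond and deliver the α-substituted butenolide directly, the hindered acetate and the silyl ether being stable to the mild aqueous base.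

Step 14
Reactants: 24 silyl-protected target
Product: 25 6β-acetoxy-3β,9α-dihydroxylabd-13-en-16,15-olide (CNP0513254.1)
Conditions: HF·pyridine, THF–pyridine, 0 → 20 °C
Reagents that add atoms: none
Why: Fluoride-mediated cleavage of the silyl ether under buffered, weakly acidic conditions (desilylation) should liberate the 3β-OH without acyl migration, elimination of the tertiary alcohol or attack on the butenolide.

Compound list

1 | (R)-(−)-carvone | O=C1C(C)=CC[C@@H](C(C)=C)C1 | starting material
2 | (5R,6S)-2,6-dimethyl-5-(prop-1-en-2-yl)cyclohex-2-en-1-one (trans-6-methylcarvone) | O=C1C(C)=CC[C@@H](C(C)=C)[C@@H]1C | intermediate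
3 | isobutyronitrile (2-methylpropanenitrile) | CC(C)C#N | starting material
4 | phenyl vinyl sulfone | C=CS(=O)(=O)c1ccccc1 | starting material
5 | lithium C9–C10 enolate of the conjugate adduct, C(CH3)2CN branch at C5 trans to the C7 isopropenyl group (not isolated) | [Li]OC1=C(C)[C@H](C(C)(C)C#N)C[C@@H](C(C)=C)[C@@H]1C | intermediate
6 | C2-lithiated Michael adduct, C10 quaternary with the CH2CH(Li)SO2Ph branch trans to the C5 branch (not isolated) | O=C1[C@@](C)(CC([Li])S(=O)(=O)c2ccccc2)[C@H](C(C)(C)C#N)C[C@@H](C(C)=C)[C@@H]1C | intermediate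
7 | 3-amino-7α-isopropenyl-4,4,8,10β-tetramethyl-2-(phenylsulfonyl)-5α-decal-2-en-9-one, formed as its lithium salt (not isolated) | C1[C@@H](C(C)=C)[C@H](C)C(=O)[C@@]2(C)CC(S(=O)(=O)c3ccccc3)=C(N)C(C)(C)[C@H]12 | intermediate
8 | 7α-isopropenyl-4,4,8α,10β-tetramethyl-2α-(phenylsulfonyl)-5α-decalin-3,9-dione (C2 epimerisable) | C1[C@@H](C(C)=C)[C@@H](C)C(=O)[C@@]2(C)C[C@@H](S(=O)(=O)c3ccccc3)C(=O)C(C)(C)[C@H]12 | intermediate
9 | 7α-isopropenyl-4,4,8α,10β-tetramethyl-5α-decalin-3,9-dione | C1[C@@H](C(C)=C)[C@@H](C)C(=O)[C@@]2(C)CCC(=O)C(C)(C)[C@H]12 | intermediate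
10 | 7α-(1-hydroperoxy-1-methoxyethyl)-4,4,8α,10β-tetramethyl-5α-decalin-3,9-dione (not isolated) | C1[C@@H](C(C)(OC)OO)[C@@H](C)C(=O)[C@@]2(C)CCC(=O)C(C)(C)[C@H]12 | intermediate
11 | 7α-acetoxy-4,4,8α,10β-tetramethyl-5α-decalin-3,9-dione (not isolated) | C1[C@@H](OC(C)=O)[C@@H](C)C(=O)[C@@]2(C)CCC(=O)C(C)(C)[C@H]12 | intermediate
12 | 4,4,8,10β-tetramethyl-5α-decal-7-ene-3,9-dione | C1C=C(C)C(=O)[C@@]2(C)CCC(=O)C(C)(C)[C@H]12 | intermediate
13 | 4,4,8,10β-tetramethyl-5α-decal-7-ene-3,6,9-trione | O=C1C=C(C)C(=O)[C@@]2(C)CCC(=O)C(C)(C)[C@H]12 | intermediate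
14 | 4,4,8α,10β-tetramethyl-5α-decalin-3,6,9-trione | O=C1C[C@@H](C)C(=O)[C@@]2(C)CCC(=O)C(C)(C)[C@H]12 | intermediate
15 | 3β,6β-dihydroxy-4,4,8α,10β-tetramethyl-5α-decalin-9-one | O[C@@H]1C[C@@H](C)C(=O)[C@@]2(C)CC[C@H](O)C(C)(C)[C@H]12 | intermediate
16 | 3β-(tert-butyldimethylsilyloxy)-6β-hydroxy-4,4,8α,10β-tetramethyl-5α-decalin-9-one | O[C@@H]1C[C@@H](C)C(=O)[C@@]2(C)CC[C@H](O[Si](C)(C)C(C)(C)C)C(C)(C)[C@H]12 | intermediate
17 | 3β-(tert-butyldimethylsilyloxy)-4,4,8α,10β-tetramethyl-9-methylene-5α-decalin-6β-ol | O[C@@H]1C[C@@H](C)C(=C)[C@@]2(C)CC[C@H](O[Si](C)(C)C(C)(C)C)C(C)(C)[C@H]12 | intermediate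
18 | 9α,11-epoxide of 17 (spiro-oxirane, oxygen on the α face) | O[C@@H]1C[C@@H](C)[C@]3(CO3)[C@@]2(C)CC[C@H](O[Si](C)(C)C(C)(C)C)C(C)(C)[C@H]12 | intermediate
19 | 9α-olate carrying the 9β-CH2CH2S+(CH3)2 chain, drawn as the zwitterion (not isolated) | O[C@@H]1C[C@@H](C)[C@]([O-])(CC[S+](C)C)[C@@]2(C)CC[C@H](O[Si](C)(C)C(C)(C)C)C(C)(C)[C@H]12 | intermediate
20 | 3β-(tert-butyldimethylsilyloxy)-4,4,8α,10β-tetramethyl-9β-vinyl-5α-decalin-6β,9α-diol | O[C@@H]1C[C@@H](C)[C@](O)(C=C)[C@@]2(C)CC[C@H](O[Si](C)(C)C(C)(C)C)C(C)(C)[C@H]12 | intermediate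
21 | 6β-acetate of 20 | CC(=O)O[C@@H]1C[C@@H](C)[C@](O)(C=C)[C@@]2(C)CC[C@H](O[Si](C)(C)C(C)(C)C)C(C)(C)[C@H]12 | intermediate
22 | 3-bromofuran-2(5H)-one | O=C1OCC=C1Br | starting material
23 | 9-(C12-alkyl)-9-borabicyclo[3.3.1]nonane from 21, boron on C12 (not isolated) | CC(=O)O[C@@H]1C[C@@H](C)[C@](O)(CCB3C4CCCC3CCC4)[C@@]2(C)CC[C@H](O[Si](C)(C)C(C)(C)C)C(C)(C)[C@H]12 | intermediate
24 | 6β-acetoxy-3β-(tert-butyldimethylsilyloxy)-9α-hydroxylabd-13-en-16,15-olide | CC(=O)O[C@@H]1C[C@@H](C)[C@](O)(CCC3=CCOC3=O)[C@@]2(C)CC[C@H](O[Si](C)(C)C(C)(C)C)C(C)(C)[C@H]12 | intermediate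
25 | 6β-acetoxy-3β,9α-dihydroxylabd-13-en-16,15-olide (CNP0513254.1) | CC(=O)O[C@@H]1C[C@@H](C)[C@](O)(CCC2=CCOC2=O)[C@@]2(C)CC[C@H](O)C(C)(C)[C@H]12 | target

Total step count: 14. Longest linear sequence: 14 steps, from 1 to 25; compounds 3, 4 and 22 are commercial.

Steps most likely to fail

Step 2. The nitrile anion may add 1,2 to the carbonyl. Alternatively the Michael addition of the congested tetrasubstituted C10 enolate may be slower than proton transfer and anionic oligomerisation of the vinyl sulfone, so that ring A never closes. The fallback sets out from 2 and returns to the route at 8. The nucleophile is changed to a neutral one: Mukaiyama–Michael addition of commercial methyl trimethylsilyl dimethylketene acetal to 2 (catalytic TMSOTf, CH2Cl2, −78 °C) should give, with silyl transfer, the regiodefined silyl enol ether ester F1. MeLi (THF, 0 °C) then releases the same C10 lithium enolate free of amine, which is treated with 4 in THF–HMPA. The sulfonyl carbanion now closes ring A at C2–C3 on the methyl ester (Dieckmann-type acylation), which gives β-keto sulfone 8 directly.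

Step 11. SN2 opening of the spiro-epoxide at the neopentyl-type C11 may be slower than thermal decay of the sulfonium ylide, returning 18 unchanged. The fallback sets out from 18, avoids both the ylide and the cross-coupling, and returns at 24. Copper-catalysed opening with CH2=CHMgBr (CuI cat., THF, −30 → 0 °C) should give the 9β-allyl-6β,9α-diol F2, and acetylation (Ac2O, DMAP) its 6β-acetate F3. Cross-metathesis of F3 with α-methylene-γ-butyrolactone (second-generation Hoveyda–Grubbs catalyst, CH2Cl2, 40 °C) should give the (E)-α-alkylidene lactone F4. Migration of the exocyclic double bond into the lactone ring (RhCl3·3H2O, EtOH, 80 °C) then gives butenolide 24.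

Step 13. Hydroboration next to the quaternary carbinol carbon may be slow. The B-alkyl coupling may also lose out to protodeboronation, β-hydride elimination or base-induced opening of the bromobutenolide. The fallback sets out from 21 and returns at 24, building the butenolide by enolate alkylation instead. Hydroboration–oxidation (9-BBN; NaBO3·4H2O) should give the primary C12 alcohol F5, and I2, PPh3 and imidazole the iodide F6. Alkylation of the lithium enolate of 3-(phenylsulfanyl)dihydrofuran-2(3H)-one (LiN(i-Pr)2, THF–HMPA, −78 → 0 °C) with F6 should give the α-phenylsulfanyl lactone F7. Oxidation to the sulfoxide (mCPBA, −78 °C) and thermal syn-elimination (toluene, 100 °C) towards the ring then gives 24.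

Further compounds

F1 | step 2 | methyl 2-methyl-2-[2,4-dimethyl-5-(prop-1-en-2-yl)-3-(trimethylsilyloxy)cyclohex-2-en-1-yl]propanoate, ester branch trans to the isopropenyl group | C[Si](C)(C)OC1=C(C)[C@H](C(C)(C)C(=O)OC)C[C@@H](C(C)=C)[C@@H]1C
F2 | step 11 | 9β-allyl-3β-(tert-butyldimethylsilyloxy)-4,4,8α,10β-tetramethyl-5α-decalin-6β,9α-diol | O[C@@H]1C[C@@H](C)[C@](O)(CC=C)[C@@]2(C)CC[C@H](O[Si](C)(C)C(C)(C)C)C(C)(C)[C@H]12
F3 | step 11 | 6β-acetate of F2 | CC(=O)O[C@@H]1C[C@@H](C)[C@](O)(CC=C)[C@@]2(C)CC[C@H](O[Si](C)(C)C(C)(C)C)C(C)(C)[C@H]12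
F4 | step 11 | (E)-α-alkylidene-γ-butyrolactone, 12(13)-ene isomer of 24 | CC(=O)O[C@@H]1C[C@@H](C)[C@](O)(C/C=C3/C(=O)OCC3)[C@@]2(C)CC[C@H](O[Si](C)(C)C(C)(C)C)C(C)(C)[C@H]12
F5 | step 13 | 6β-acetoxy-3β-(tert-butyldimethylsilyloxy)-9β-(2-hydroxyethyl)-4,4,8α,10β-tetramethyl-5α-decalin-9α-ol | CC(=O)O[C@@H]1C[C@@H](C)[C@](O)(CCO)[C@@]2(C)CC[C@H](O[Si](C)(C)C(C)(C)C)C(C)(C)[C@H]12
F6 | step 13 | 6β-acetoxy-3β-(tert-butyldimethylsilyloxy)-9β-(2-iodoethyl)-4,4,8α,10β-tetramethyl-5α-decalin-9α-ol | CC(=O)O[C@@H]1C[C@@H](C)[C@](O)(CCI)[C@@]2(C)CC[C@H](O[Si](C)(C)C(C)(C)C)C(C)(C)[C@H]12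
F7 | step 13 | 13-(phenylsulfanyl)-13,14-dihydro derivative of 24 (C13 epimers) | CC(=O)O[C@@H]1C[C@@H](C)[C@](O)(CCC3(Sc4ccccc4)CCOC3=O)[C@@]2(C)CC[C@H](O[Si](C)(C)C(C)(C)C)C(C)(C)[C@H]12
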